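**Strategy**

The route rests on cutting ring C at C3–C4. Because C3 is a methylene and C4 the ketone carbon, this bond is the C=C of the flavanone's silyl enol ether, while C2 is a benzylic aryl ether carbon flanked by O1. Ring-closing metathesis therefore forms C3=C4, closes ring C and delivers C4 at the ketone oxidation level in one operation without touching C2. The precursor is an (S)-1-arylallyl aryl ether, made by iridium-catalysed allylic etherification, whose ring A carries an ortho 1-silyloxyvinyl group. C8 stays unsubstituted until after cyclisation, and the ring B phenol is masked as a triisopropylsilyl ether that differs from the enol silyl group.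

Key step: step 7

Assumption: the (Sa,Sc,Sc) phosphoramidite is taken to give the (S)-configured branched ether from an (E)-cinnamyl-type carbonate and an oxygen nucleophile, as is usual for this ligand family; if the sense were opposite here, the mirror-image ligand would be used with nothing else changed.

**Route**

Step 1
Reactants: 1 3,4,5-trimethoxyphenol
Product: 2 1-(2-hydroxy-4,5,6-trimethoxyphenyl)ethan-1-one
Conditions: AcOH, BF3·OEt2 (3 equiv), 90 °C; aqueous work-up
Reagents that add atoms: acetic acid, CC(=O)O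
Why: Friedel–Crafts C-acylation of a very electron-rich phenol at one of its two equivalent ortho positions, with chelation of the resulting ortho-hydroxy ketone preventing a second acylation.

Step 2
Reactants: 3 methyl (E)-4-hydroxycinnamate
Product: 4 methyl (2E)-3-[4-(triisopropylsilyloxy)phenyl]prop-2-enoate
Conditions: TIPSCl, imidazole, DMF, 25 °C
Reagents that add atoms: chlorotriisopropylsilane, CC(C)[Si](Cl)(C(C)C)C(C)C
Why: Imidazole-promoted silylation of the phenol; the bulky triisopropylsilyl ether is chosen because it should resist the lithium aryloxide and alkoxide of step 5, the amide base of step 6 and BCl3 in step 8, and it is a different silyl group from the enol ether made in step 6.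

Step 3
Reactants: 4 methyl (2E)-3-[4-(triisopropylsilyloxy)phenyl]prop-2-enoate
Product: 5 (2E)-3-[4-(triisopropylsilyloxy)phenyl]prop-2-en-1-ol
Conditions: i-Bu2AlH (2.3 equiv), CH2Cl2, −78 °C; aq. KNaC4H4O6 work-up
Reagents that add atoms: none
Why: 1,2-Reduction of the conjugated ester with i-Bu2AlH should stop at the (E)-allylic alcohol at low temperature without touching the alkene or the silyl ether.

Step 4
Reactants: 5 (2E)-3-[4-(triisopropylsilyloxy)phenyl]prop-2-en-1-ol
Product: 6 tert-butyl (2E)-3-[4-(triisopropylsilyloxy)phenyl]prop-2-en-1-yl carbonate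
Conditions: Boc2O, DMAP (10 mol %), CH2Cl2, 0 → 25 °C
Reagents that add atoms: di-tert-butyl dicarbonate, CC(C)(C)OC(=O)OC(=O)OC(C)(C)C
Why: DMAP-catalysed O-acylation gives the allylic tert-butyl carbonate, chosen as leaving group because the tert-butoxide it releases in step 5 is too hindered to compete as a nucleophile.

Step 5
Reactants: 2 1-(2-hydroxy-4,5,6-trimethoxyphenyl)ethan-1-one; 6 tert-butyl (2E)-3-[4-(triisopropylsilyloxy)phenyl]prop-2-en-1-yl carbonate
Product: 8 1-[2-({(1S)-1-[4-(triisopropylsilyloxy)phenyl]prop-2-en-1-yl}oxy)-4,5,6-trimethoxyphenyl]ethan-1-one, via lithium aryloxide 7 (not isolated)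
Conditions: 2 (1.4 equiv), LiN(SiMe3)2 (1.3 equiv), THF, 0 °C; then 6 (1.0 equiv), [Ir(cod)Cl]2 (2 mol %), (Sa,Sc,Sc)-O,O'-(1,1'-binaphthyl-2,2'-diyl) N,N-bis(1-phenylethyl)phosphoramidite (4 mol %, pre-activated with n-PrNH2), THF, 25 °C; water work-up
Reagents that add atoms: none
Why: Iridium-catalysed asymmetric allylic etherification, in which the cyclometalated iridium–phosphoramidite complex ionises the carbonate to an η3-allyl species that the aryloxide attacks at the aryl-bearing terminus to give the branched ether, the (Sa,Sc,Sc) ligand fixing the face of attack so that the new stereocentre (the future C2) is (S).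

Step 6
Reactants: 8 1-[2-({(1S)-1-[4-(triisopropylsilyloxy)phenyl]prop-2-en-1-yl}oxy)-4,5,6-trimethoxyphenyl]ethan-1-one
Product: 10 (1S)-1-[4-(triisopropylsilyloxy)phenyl]prop-2-en-1-yl 2-[1-(tert-butyldimethylsilyloxy)ethenyl]-3,4,5-trimethoxyphenyl ether, via potassium enolate 9 (not isolated)
Conditions: KN(SiMe3)2 (1.15 equiv), THF, −78 °C; then TBSCl (1.3 equiv), −78 → 0 °C; aq. NaHCO3 work-up
Reagents that add atoms: tert-butyl(chloro)dimethylsilane, CC(C)(C)[Si](C)(C)Cl
Why: Kinetic deprotonation of the acetyl methyl group, the only readily acidic site, followed by O-silylation of the potassium enolate gives the silyl enol ether; the base-mediated protocol avoids Lewis-acidic silyl triflates that could ionise the doubly activated C–O bond at the stereocentre, which itself is not deprotonated at −78 °C.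

Step 7
Reactants: 10 (1S)-1-[4-(triisopropylsilyloxy)phenyl]prop-2-en-1-yl 2-[1-(tert-butyldimethylsilyloxy)ethenyl]-3,4,5-trimethoxyphenyl ether
Product: 11 (2S)-4-(tert-butyldimethylsilyloxy)-5,6,7-trimethoxy-2-[4-(triisopropylsilyloxy)phenyl]-2H-chromene
Conditions: second-generation Grubbs catalyst (H2IMes)(PCy3)Cl2Ru=CHPh (5–10 mol %), 1,4-benzoquinone (10–20 mol %), degassed toluene (0.005 M), 50 °C, argon sparge, dark
Reagents that add atoms: none
Why: The ruthenium benzylidene should load onto the monosubstituted vinyl group, because the 1,1-disubstituted enol ether flanked by a di-ortho-substituted arene is too hindered to initiate, and the new alkylidene then adds across the enol ether C=C in an intramolecular [2+2] cycloaddition whose cycloreversion leaves Ru=CH2, which turns over with loss of ethylene. The closest known reaction type is ring-closing metathesis of a terminal olefin onto a silyl enol ether to give a cyclic silyl enol ether. Ring C closes as a six-membered ring with the new C3=C4 bond endocyclic, helped by the ortho disposition of the two arms on ring A. No stereocentre is formed, and C2, set in step 5, only has to survive, which is why 1,4-benzoquinone is added to quench ruthenium hydrides that would move the vinyl double bond towards C2 and erase it, and why the temperature is kept well below that of aromatic Claisen rearrangement or chromene ring-opening. The step needs chemoselectivity for the six-membered closure, and the substrate secures it: C8 is still C–H, so no second alkene can close a seven-membered ring, dilution suppresses vinyl–vinyl dimerisation, and the trisubstituted enol ether product does not re-enter the cycle.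

Step 8
Reactants: 11 (2S)-4-(tert-butyldimethylsilyloxy)-5,6,7-trimethoxy-2-[4-(triisopropylsilyloxy)phenyl]-2H-chromene
Product: 13 (2S)-5-hydroxy-6,7-dimethoxy-2-[4-(triisopropylsilyloxy)phenyl]chroman-4-one, via trimethoxyflavanone 12 (not isolated)
Conditions: HCl (1 M in Et2O, 1.1 equiv), MeOH (3 equiv), CH2Cl2, 0 °C; volatiles removed; then BCl3 (1.5 equiv), CH2Cl2, −78 → −10 °C; H2O quench
Reagents that add atoms: none
Why: Acid-catalysed protodesilylation (protonation at C3, silyl transfer to methanol) unmasks the C4 ketone, after which BCl3 binds the carbonyl and the peri 5-OMe in a six-membered chelate so that chloride removes only that methyl group (chelation-controlled ether cleavage), leaving 6-OMe, 7-OMe and the aryl silyl ether.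

Step 9
Reactants: 13 (2S)-5-hydroxy-6,7-dimethoxy-2-[4-(triisopropylsilyloxy)phenyl]chroman-4-one; 14 3-methylbut-2-en-1-ol (prenol)
Product: 15 (2S)-6,7-dimethoxy-5-[(3-methylbut-2-en-1-yl)oxy]-2-[4-(triisopropylsilyloxy)phenyl]chroman-4-one
Conditions: 14 (1.5 equiv), PPh3, DIAD, THF, 0 → 25 °C
Reagents that add atoms: none
Why: Mitsunobu etherification of the only free hydroxyl (O5) with a primary allylic alcohol runs under essentially neutral conditions, so the flavanone should not open to the 2'-hydroxychalcone as it could under base-mediated alkylation.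

Step 10
Reactants: 15 (2S)-6,7-dimethoxy-5-[(3-methylbut-2-en-1-yl)oxy]-2-[4-(triisopropylsilyloxy)phenyl]chroman-4-one
Product: 18 (2S)-5-hydroxy-6,7-dimethoxy-8-(3-methylbut-2-en-1-yl)-2-[4-(triisopropylsilyloxy)phenyl]chroman-4-one, via C6 dienone 16 (not isolated), via C8 dienone 17 (not isolated)
Conditions: Eu(fod)3 (fod = 6,6,7,7,8,8,8-heptafluoro-2,2-dimethyloctane-3,5-dionate; 10 mol %), acid-free CHCl3, 60 °C
Reagents that add atoms: none
Why: Lewis-acid-catalysed Claisen–Cope (para-Claisen) rearrangement, in which Eu(fod)3 chelated between the C4 carbonyl and O5 triggers the [3,3] shift to C6, whose dienone cannot tautomerise because C6 carries OMe, so a second [3,3] (Cope) shift carries the allyl unit on to C8, the only carbon that can rearomatise, restoring the normal prenyl connectivity and the 5-OH without involving C2.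

Step 11
Reactants: 18 (2S)-5-hydroxy-6,7-dimethoxy-8-(3-methylbut-2-en-1-yl)-2-[4-(triisopropylsilyloxy)phenyl]chroman-4-one
Product: 19 (2S)-5-hydroxy-2-(4-hydroxyphenyl)-6,7-dimethoxy-8-(3-methylbut-2-en-1-yl)chroman-4-one (CNP0104932.1)
Conditions: Bu4NF (1.2 equiv), AcOH (1.5 equiv), THF, 0 °C
Reagents that add atoms: none
Why: Fluoride-mediated cleavage of the aryl silyl ether, buffered with acetic acid so that no phenoxide base is present to open ring C by retro-oxa-Michael reaction and racemise C2.

**Compound list**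

1 | 3,4,5-trimethoxyphenol | COc1cc(O)cc(OC)c1OC | starting material
2 | 1-(2-hydroxy-4,5,6-trimethoxyphenyl)ethan-1-one | CC(=O)c1c(O)cc(OC)c(OC)c1OC | intermediate
3 | methyl (E)-4-hydroxycinnamate | COC(=O)/C=C/c1ccc(O)cc1 | starting material
4 | methyl (2E)-3-[4-(triisopropylsilyloxy)phenyl]prop-2-enoate | COC(=O)/C=C/c1ccc(O[Si](C(C)C)(C(C)C)C(C)C)cc1 | intermediate
5 | (2E)-3-[4-(triisopropylsilyloxy)phenyl]prop-2-en-1-ol | OC/C=C/c1ccc(O[Si](C(C)C)(C(C)C)C(C)C)cc1 | intermediate
6 | tert-butyl (2E)-3-[4-(triisopropylsilyloxy)phenyl]prop-2-en-1-yl carbonate | CC(C)(C)OC(=O)OC/C=C/c1ccc(O[Si](C(C)C)(C(C)C)C(C)C)cc1 | intermediate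
7 | lithium 2-acetyl-3,4,5-trimethoxyphenoxide (not isolated) | [Li+].CC(=O)c1c([O-])cc(OC)c(OC)c1OC | intermediate
8 | 1-[2-({(1S)-1-[4-(triisopropylsilyloxy)phenyl]prop-2-en-1-yl}oxy)-4,5,6-trimethoxyphenyl]ethan-1-one | C=C[C@H](Oc1cc(OC)c(OC)c(OC)c1C(C)=O)c1ccc(O[Si](C(C)C)(C(C)C)C(C)C)cc1 | intermediate
9 | potassium 1-[2-({(1S)-1-[4-(triisopropylsilyloxy)phenyl]prop-2-en-1-yl}oxy)-4,5,6-trimethoxyphenyl]ethen-1-olate (not isolated) | C=C[C@H](Oc1cc(OC)c(OC)c(OC)c1C(=C)[O-])c1ccc(O[Si](C(C)C)(C(C)C)C(C)C)cc1.[K+] | intermediate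
10 | (1S)-1-[4-(triisopropylsilyloxy)phenyl]prop-2-en-1-yl 2-[1-(tert-butyldimethylsilyloxy)ethenyl]-3,4,5-trimethoxyphenyl ether | C=C[C@H](Oc1cc(OC)c(OC)c(OC)c1C(=C)O[Si](C)(C)C(C)(C)C)c1ccc(O[Si](C(C)C)(C(C)C)C(C)C)cc1 | intermediate
11 | (2S)-4-(tert-butyldimethylsilyloxy)-5,6,7-trimethoxy-2-[4-(triisopropylsilyloxy)phenyl]-2H-chromene | COc1cc2c(c(OC)c1OC)C(O[Si](C)(C)C(C)(C)C)=C[C@@H](c1ccc(O[Si](C(C)C)(C(C)C)C(C)C)cc1)O2 | intermediate
12 | (2S)-5,6,7-trimethoxy-2-[4-(triisopropylsilyloxy)phenyl]chroman-4-one (not isolated) | COc1cc2c(c(OC)c1OC)C(=O)C[C@@H](c1ccc(O[Si](C(C)C)(C(C)C)C(C)C)cc1)O2 | intermediate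
13 | (2S)-5-hydroxy-6,7-dimethoxy-2-[4-(triisopropylsilyloxy)phenyl]chroman-4-one | COc1cc2c(c(O)c1OC)C(=O)C[C@@H](c1ccc(O[Si](C(C)C)(C(C)C)C(C)C)cc1)O2 | intermediate
14 | 3-methylbut-2-en-1-ol (prenol) | CC(C)=CCO | starting material
15 | (2S)-6,7-dimethoxy-5-[(3-methylbut-2-en-1-yl)oxy]-2-[4-(triisopropylsilyloxy)phenyl]chroman-4-one | COc1cc2c(c(OCC=C(C)C)c1OC)C(=O)C[C@@H](c1ccc(O[Si](C(C)C)(C(C)C)C(C)C)cc1)O2 | intermediate
16 | (2S)-6,7-dimethoxy-6-(2-methylbut-3-en-2-yl)-2-[4-(triisopropylsilyloxy)phenyl]-2,3-dihydro-4H-chromene-4,5(6H)-dione, C6 epimers (not isolated) | COC1=CC2=C(C(=O)C1(OC)C(C)(C)C=C)C(=O)C[C@@H](c1ccc(O[Si](C(C)C)(C(C)C)C(C)C)cc1)O2 | intermediate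
17 | (2S)-6,7-dimethoxy-8-(3-methylbut-2-en-1-yl)-2-[4-(triisopropylsilyloxy)phenyl]-2,3-dihydro-4H-chromene-4,5(8H)-dione, C8 epimers (not isolated) | COC1=C(OC)C(CC=C(C)C)C2=C(C1=O)C(=O)C[C@@H](c1ccc(O[Si](C(C)C)(C(C)C)C(C)C)cc1)O2 | intermediate
18 | (2S)-5-hydroxy-6,7-dimethoxy-8-(3-methylbut-2-en-1-yl)-2-[4-(triisopropylsilyloxy)phenyl]chroman-4-one | COc1c(O)c2c(c(CC=C(C)C)c1OC)O[C@H](c1ccc(O[Si](C(C)C)(C(C)C)C(C)C)cc1)CC2=O | intermediate
19 | (2S)-5-hydroxy-2-(4-hydroxyphenyl)-6,7-dimethoxy-8-(3-methylbut-2-en-1-yl)chroman-4-one | COc1c(O)c2c(c(CC=C(C)C)c1OC)O[C@H](c1ccc(O)cc1)CC2=O | target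

**Step count and risks**

Total step count: 11. Longest linear sequence: 10 steps (steps 2 to 11, from 3).

Steps most likely to fail:

1. Step 7 (key step). Cyclisation onto the crowded, electron-rich enol ether may be slower than catalyst decay, so that double-bond migration at the allylic ether (with loss of the C2 configuration) and intermolecular coupling of vinyl groups take over. The fallback closes ring C by Friedel–Crafts acylation at C4–C4a instead; it sets out from 1 and 6 and returns at 12. Phenol 1 is converted with LiN(SiMe3)2 into lithium 3,4,5-trimethoxyphenoxide F1, an unhindered and unchelated nucleophile, which is etherified with 6 under the iridium conditions of step 5 to give (1S)-1-[4-(triisopropylsilyloxy)phenyl]prop-2-en-1-yl 3,4,5-trimethoxyphenyl ether F2. Anti-Markovnikov hydroboration with 9-BBN in THF gives 9-{(3S)-3-[4-(triisopropylsilyloxy)phenyl]-3-(3,4,5-trimethoxyphenoxy)propyl}-9-borabicyclo[3.3.1]nonane F3, which is oxidised in the same flask (H2O2, aq. KH2PO4/K2HPO4) to (3S)-3-[4-(triisopropylsilyloxy)phenyl]-3-(3,4,5-trimethoxyphenoxy)propan-1-ol F4. TEMPO/PhI(OAc)2 in aqueous MeCN should give (3S)-3-[4-(triisopropylsilyloxy)phenyl]-3-(3,4,5-trimethoxyphenoxy)propanoic acid F5. (CF3CO)2O in CH2Cl2 at 0 °C should then acylate either of the two equivalent positions ortho to the ether oxygen and give 12, which re-enters the route at the BCl3 stage of step 8.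

2. Step 5. Attack of the chelated, ortho-acylated aryloxide on the allyliridium intermediate may be sluggish, and the electron-rich branched ether may re-ionise, eroding the branched selectivity and the enantiopurity. The fallback sets the stereocentre with a small oxygen nucleophile and forms the aryl ether by SN2 displacement; it sets out from 6 and returns at 8. Iridium-catalysed allylic substitution of 6 with KOSiEt3 ([Ir(cod)Cl]2 and the mirror-image (Ra,Rc,Rc) phosphoramidite, CH2Cl2, 25 °C) should give triethyl({(1R)-1-[4-(triisopropylsilyloxy)phenyl]prop-2-en-1-yl}oxy)silane F6. HF·pyridine buffered with pyridine in THF at 0 °C removes the alkyl silyl group only and gives (1R)-1-[4-(triisopropylsilyloxy)phenyl]prop-2-en-1-ol F7. Mitsunobu coupling of F7 with phenol 2 (PPh3, DIAD, toluene, 0 °C) should then give 8 with inversion to the (S) configuration.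

3. Step 10. The prenyl group may be lost heterolytically before or after the first [3,3] shift (returning the phenol), the cascade may stall at the cross-conjugated dienone, or the Lewis acid may open ring C at C2 on prolonged heating. The fallback attaches the prenyl group by cross-coupling at the only free position of ring A, bypassing steps 9 and 10; it sets out from 13 and returns at 18. Iodination with N-iodosuccinimide in DMF at 0 → 25 °C should take place at C8, the sole and strongly activated C–H of ring A, to give (2S)-5-hydroxy-8-iodo-6,7-dimethoxy-2-[4-(triisopropylsilyloxy)phenyl]chroman-4-one F8. Stille coupling with Bu3SnCH2CH=CMe2 (Pd(PPh3)4, DMF, 90 °C), which needs no base, should then give 18.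

**Further compounds**

F1 | step 7 | lithium 3,4,5-trimethoxyphenoxide | [Li+].COc1cc([O-])cc(OC)c1OC
F2 | step 7 | (1S)-1-[4-(triisopropylsilyloxy)phenyl]prop-2-en-1-yl 3,4,5-trimethoxyphenyl ether | C=C[C@H](Oc1cc(OC)c(OC)c(OC)c1)c1ccc(O[Si](C(C)C)(C(C)C)C(C)C)cc1
F3 | step 7 | 9-{(3S)-3-[4-(triisopropylsilyloxy)phenyl]-3-(3,4,5-trimethoxyphenoxy)propyl}-9-borabicyclo[3.3.1]nonane | C1CCC2CCCC1B2CC[C@H](Oc1cc(OC)c(OC)c(OC)c1)c1ccc(O[Si](C(C)C)(C(C)C)C(C)C)cc1
F4 | step 7 | (3S)-3-[4-(triisopropylsilyloxy)phenyl]-3-(3,4,5-trimethoxyphenoxy)propan-1-ol | OCC[C@H](Oc1cc(OC)c(OC)c(OC)c1)c1ccc(O[Si](C(C)C)(C(C)C)C(C)C)cc1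
F5 | step 7 | (3S)-3-[4-(triisopropylsilyloxy)phenyl]-3-(3,4,5-trimethoxyphenoxy)propanoic acid | OC(=O)C[C@H](Oc1cc(OC)c(OC)c(OC)c1)c1ccc(O[Si](C(C)C)(C(C)C)C(C)C)cc1
F6 | step 5 | triethyl({(1R)-1-[4-(triisopropylsilyloxy)phenyl]prop-2-en-1-yl}oxy)silane | C=C[C@@H](O[Si](CC)(CC)CC)c1ccc(O[Si](C(C)C)(C(C)C)C(C)C)cc1
F7 | step 5 | (1R)-1-[4-(triisopropylsilyloxy)phenyl]prop-2-en-1-ol | C=C[C@@H](O)c1ccc(O[Si](C(C)C)(C(C)C)C(C)C)cc1
F8 | step 10 | (2S)-5-hydroxy-8-iodo-6,7-dimethoxy-2-[4-(triisopropylsilyloxy)phenyl]chroman-4-one | COc1c(O)c2c(c(I)c1OC)O[C@H](c1ccc(O[Si](C(C)C)(C(C)C)C(C)C)cc1)CC2=O
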